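The 14-membered ring is closed at C1–C2 (C1 = ring CH bearing the acrylate, C2 = its CH2 neighbour towards C4) by a radical SH2′ macrocyclisation. It exploits the 1,3-relationship between C13–OH and C1 across C14 and the carboxyl on Cα: these are tied into a temporary δ-lactone (O, C=O, Cα, C1, C14, C13) whose Cα carries CH2SO2Ph. A primary C2 radical adds to C1, the lactone β-carbon, anti to the C13 side chain, and loss of PhSO2• unveils the exo-methylene: one operation closes the macrocycle, sets C1 from C13 and installs the α-methylene unit. The precursor is an open-chain iodide bearing a 3-(phenylsulfonylmethyl)-5,6-dihydropyran-2-one.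

Key step: step 13

Atom labels used below: ring carbons C1 (CH bearing the acrylate), C2, C3, C4 (C(CH3)OH), C5 (CHOAc), C6, C7, C8 (CH3), C9, C10, C11, C12 (CH3), C13 (CHOH), C14; Cα is the acrylate carbon on C1. Target configuration: 1R, 4R, 5S, 13S, 8E, 11E.

Assumption: (−)-Ipc2BOMe is the enantiomer made from (+)-α-pinene; its allylborane adds to the Si face of aldehydes (benzaldehyde gives the S alcohol).

Step 1
Reactants: 1 geranyl acetate
Product: 2 (2E,6E)-8-hydroxy-3,7-dimethylocta-2,6-dien-1-yl acetate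
Conditions: SeO2 (0.4 equiv), t-BuOOH (70% aq.), salicylic acid (cat.), CH2Cl2, rt
Reagents that add atoms: tert-butyl hydroperoxide, CC(C)(C)OO
Why: Riley allylic oxidation (ene reaction, then [2,3]-shift) attacks the electron-rich terminal alkene at its E-methyl group (the future C3), the C8=C9 alkene being deactivated by the allylic acetate.

Step 2
Reactants: 2 (2E,6E)-8-hydroxy-3,7-dimethylocta-2,6-dien-1-yl acetate
Product: 3 (2E)-5-[(2S,3S)-3-(hydroxymethyl)-3-methyloxiran-2-yl]-3-methylpent-2-en-1-yl acetate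
Conditions: Ti(OiPr)4 (10 mol%), L-(+)-diethyl tartrate (12 mol%), t-BuOOH (decane), 4 Å MS, CH2Cl2, −20 °C
Reagents that add atoms: tert-butyl hydroperoxide, CC(C)(C)OO
Why: Sharpless asymmetric epoxidation is hydroxyl-directed, so only the C4=C5 allylic-alcohol alkene reacts, and L-(+)-tartrate should give the (4S,5S)-epoxide (the same facial sense that turns E-2-hexen-1-ol into its (2S,3S)-epoxide).

Step 3
Reactants: 3 (2E)-5-[(2S,3S)-3-(hydroxymethyl)-3-methyloxiran-2-yl]-3-methylpent-2-en-1-yl acetate
Product: 5 (2E,6S,7R)-3,7-dimethylnona-2,8-diene-1,6,7-triol, via terminal-epoxide dialkoxide 4 (not isolated)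
Conditions: Me3S+ I− (6 equiv), n-BuLi (5.8 equiv), THF, −10 °C to rt
Reagents that add atoms: trimethylsulfonium iodide, C[S+](C)C.[I-]
Why: Payne rearrangement (the C3 alkoxide opens the epoxide at C4 with inversion) gives a terminal epoxide that the sulfonium ylide opens at C3, and ylide-mediated loss of Me2S (one-carbon homologation of an epoxide to an allylic alcohol) leaves the C2=C3 vinyl group, so C4 becomes R while C5 stays S; the excess ylide also removes the C10 acetate.

Step 4
Reactants: 5 (2E,6S,7R)-3,7-dimethylnona-2,8-diene-1,6,7-triol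
Product: 6 (2E,6S,7R)-7-hydroxy-3,7-dimethylnona-2,8-diene-1,6-diyl diacetate
Conditions: Ac2O (2.3 equiv), pyridine, DMAP (5 mol%), CH2Cl2, 0 °C
Reagents that add atoms: acetic anhydride, CC(=O)OC(C)=O
Why: DMAP-catalysed acylation esterifies the primary allylic (C10) and secondary (C5) hydroxyls, while the tertiary C4 hydroxyl is too hindered to react at 0 °C.

Step 5
Reactants: 6 (2E,6S,7R)-7-hydroxy-3,7-dimethylnona-2,8-diene-1,6-diyl diacetate; 7 propargyl alcohol
Product: 9 (3R,4S,7E,10E)-3,12-dihydroxy-3,7,11-trimethyldodeca-1,7,10-trien-4-yl acetate, via alkenylalane 8 (not isolated)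
Conditions: 7, Me3Al (3 equiv), Cp2ZrCl2 (0.25 equiv), ClCH2CH2Cl, 0 °C to rt; then 6, Pd(PPh3)4 (5 mol%), THF, rt
Reagents that add atoms: trimethylaluminium, C[Al](C)C
Why: Negishi Zr-catalysed syn-carboalumination puts methyl on C12 and aluminium on C11 (E-alkenylalane), and zerovalent palladium ionises only the primary allylic acetate, so allyl–alkenyl cross-coupling joins C10 to C11 at the less hindered terminus with retention of both alkene geometries.

Step 6
Reactants: 9 (3R,4S,7E,10E)-3,12-dihydroxy-3,7,11-trimethyldodeca-1,7,10-trien-4-yl acetate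
Product: 11 (2E,5E,9S,10R)-1,10,12-trihydroxy-2,6,10-trimethyldodeca-2,5-dien-9-yl acetate, via B-alkyl-9-BBN adduct 10 (not isolated)
Conditions: 9-BBN (3.5 equiv), THF, 0 °C to rt; then NaBO3·4H2O, THF/H2O, rt
Reagents that add atoms: sodium perborate, [Na+].[Na+].O[B-]1(O)OO[B-](O)(O)OO1
Why: Hydroboration–oxidation with bulky 9-BBN is anti-Markovnikov and selective for the only monosubstituted alkene (C2=C3) over the two trisubstituted ones, and perborate oxidation should spare the acetate.

Step 7
Reactants: 11 (2E,5E,9S,10R)-1,10,12-trihydroxy-2,6,10-trimethyldodeca-2,5-dien-9-yl acetate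
Product: 12 (2E,5E,9S,10R)-10,12-dihydroxy-2,6,10-trimethyl-1-oxododeca-2,5-dien-9-yl acetate
Conditions: MnO2 (20 equiv), CH2Cl2, rt
Reagents that add atoms: none
Why: Allylic oxidation with MnO2 takes only the allylic primary alcohol (C13) to the E-enal and leaves the saturated primary C2 alcohol and the tertiary alcohol.

Step 8
Reactants: 12 (2E,5E,9S,10R)-10,12-dihydroxy-2,6,10-trimethyl-1-oxododeca-2,5-dien-9-yl acetate
Product: 13 (2E,5E,9S,10R)-10-hydroxy-12-iodo-2,6,10-trimethyl-1-oxododeca-2,5-dien-9-yl acetate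
Conditions: I2, PPh3, imidazole, CH2Cl2, 0 °C
Reagents that add atoms: iodine, II
Why: Appel-type iodination converts the single primary alcohol into the C2 iodide by SN2 displacement of its alkoxyphosphonium salt, the tertiary C4 hydroxyl being inert.

Step 9
Reactants: 13 (2E,5E,9S,10R)-10-hydroxy-12-iodo-2,6,10-trimethyl-1-oxododeca-2,5-dien-9-yl acetate
Product: 15 (3R,4S,7E,10E,12S)-3,12-dihydroxy-1-iodo-3,7,11-trimethylpentadeca-7,10,14-trien-4-yl acetate, via diisopinocampheylborinate 14 (not isolated)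
Conditions: (−)-Ipc2BOMe, allylMgBr, Et2O, −78 °C to rt, salts filtered off; then 13, Et2O, −78 °C; NaBO3·4H2O, THF/H2O, rt
Reagents that add atoms: allylmagnesium bromide, C=CC[Mg]Br
Why: Brown allylboration through a closed chair transition state is reagent-controlled, the (+)-α-pinene-derived borane adding allyl to the Si face of the enal to set C13 as S, with no influence expected from the distant C4 and C5 centres.

Step 10
Reactants: 16 2-(bromomethyl)acrylic acid
Product: 17 2-[(phenylsulfonyl)methyl]acrylic acid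
Conditions: PhSO2Na, MeOH, reflux
Reagents that add atoms: sodium benzenesulfinate, [Na+].[O-]S(=O)c1ccccc1
Why: Allylic substitution of bromide by sulfinate (S-alkylation, SN2 or SN2′ giving the same product) forms the allyl sulfone.

Step 11
Reactants: 15 (3R,4S,7E,10E,12S)-3,12-dihydroxy-1-iodo-3,7,11-trimethylpentadeca-7,10,14-trien-4-yl acetate; 17 2-[(phenylsulfonyl)methyl]acrylic acid
Product: 18 (3R,4S,7E,10E,12S)-4-acetoxy-3-hydroxy-1-iodo-3,7,11-trimethylpentadeca-7,10,14-trien-12-yl 2-[(phenylsulfonyl)methyl]prop-2-enoate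
Conditions: DCC, DMAP (10 mol%), CH2Cl2, 0 °C to rt
Reagents that add atoms: none
Why: Steglich esterification acylates the secondary allylic C13 hydroxyl, the tertiary C4 hydroxyl being too hindered to compete.

Step 12
Reactants: 18 (3R,4S,7E,10E,12S)-4-acetoxy-3-hydroxy-1-iodo-3,7,11-trimethylpentadeca-7,10,14-trien-12-yl 2-[(phenylsulfonyl)methyl]prop-2-enoate
Product: 19 (6S)-6-[(2E,5E,9S,10R)-9-acetoxy-10-hydroxy-12-iodo-6,10-dimethyldodeca-2,5-dien-2-yl]-3-[(phenylsulfonyl)methyl]-5,6-dihydro-2H-pyran-2-one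
Conditions: second-generation Grubbs catalyst RuCl2(=CHPh)(H2IMes)(PCy3) (10 mol%), 1,4-benzoquinone (20 mol%), toluene (5 mM), 80 °C
Reagents that add atoms: none
Why: Ring-closing metathesis between the monosubstituted C1=CH2 alkene and the 1,1-disubstituted acrylate closes the six-membered unsaturated lactone with loss of ethylene, the trisubstituted alkenes being inert and benzoquinone suppressing isomerisation of the skipped diene.

Step 13
Reactants: 19 (6S)-6-[(2E,5E,9S,10R)-9-acetoxy-10-hydroxy-12-iodo-6,10-dimethyldodeca-2,5-dien-2-yl]-3-[(phenylsulfonyl)methyl]-5,6-dihydro-2H-pyran-2-one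
Product: 20 (1R,4R,5S,8E,11E,13S)-5-acetoxy-4-hydroxy-4,8,12-trimethylcyclotetradeca-8,11-diene whose C1 carries C(=CH2)C(=O) closed as a δ-lactone onto the C13 oxygen (3-methylenetetrahydropyran-2-one bridging C1 and C13, C2 and C12 trans on the lactone)
Conditions: (Bu3Sn)2 (1.5 equiv), hν (sunlamp), benzene (2 mM), 80 °C
Reagents that add atoms: none
Why: Proposed new method: photolysis of (Bu3Sn)2 gives Bu3Sn•, which abstracts iodine from C2; the nucleophilic primary radical adds to C1, the β-carbon of the electron-poor lactone, and the α-acyl radical expels PhSO2• by β-scission (SH2′), which regenerates Bu3Sn• from the ditin. The closest known reactions are Keck-type radical allylation of alkyl iodides with 2-(alkoxycarbonyl)allyl sulfones or stannanes and tin-mediated radical macrocyclisation of ω-iodoalkyl enones and enoates; new here are the macrocyclic setting and attack at the substituted terminus of the allyl sulfone. The 14-membered carbocycle closes in the 14-exo-trig mode (C1 inside, Cα outside the new ring), the δ-lactone being already present. C1 is controlled by C13: in the half-chair lactone the C13 side chain is pseudo-equatorial and the radical should attack C1 axially from the opposite face, giving the trans-4,6-disubstituted lactone, that is 1R from 13S. The step needs chemoselectivity for C1 over the C8=C9 and C11=C12 alkenes (only the lactone alkene is electron-poor), cyclisation over intermolecular addition (high dilution), and iodine abstraction faster than stannyl attack on the allyl sulfone (hence an iodide and not a bromide).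

Step 14
Reactants: 20 bridged α-methylene δ-lactone macrocycle
Product: 22 CNP0201062.1, methyl 2-[(1R,4R,5S,8E,11E,13S)-5-acetoxy-4,13-dihydroxy-4,8,12-trimethylcyclotetradeca-8,11-dien-1-yl]prop-2-enoate, via lithium carboxylate 21 (not isolated)
Conditions: LiOH·H2O (1.1 equiv), THF/H2O (4:1), 0 °C; concentrate; MeI (5 equiv), DMF, rt
Reagents that add atoms: lithium hydroxide, [Li+].[OH-]; iodomethane, CI
Why: Saponification of the strained conjugated δ-lactone should be much faster than that of the hindered secondary C5 acetate, and the carboxylate, which is also a poor acceptor for conjugate addition of the C13 alkoxide, is then O-methylated by SN2 on MeI.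

Compound list
1 | geranyl acetate | CC(C)=CCC/C(C)=C/COC(C)=O | starting material
2 | (2E,6E)-8-hydroxy-3,7-dimethylocta-2,6-dien-1-yl acetate | OC/C(C)=C/CC/C(C)=C/COC(C)=O | intermediate
3 | (2E)-5-[(2S,3S)-3-(hydroxymethyl)-3-methyloxiran-2-yl]-3-methylpent-2-en-1-yl acetate | OC[C@]1(C)O[C@H]1CC/C(C)=C/COC(C)=O | intermediate
4 | dilithium (2E,6S)-3-methyl-6-[(2R)-2-methyloxiran-2-yl]hex-2-ene-1,6-diolate (not isolated) | [Li+].[Li+].[O-]C/C=C(\C)CC[C@H]([O-])[C@@]1(C)CO1 | intermediate
5 | (2E,6S,7R)-3,7-dimethylnona-2,8-diene-1,6,7-triol | C=C[C@@](C)(O)[C@@H](O)CC/C(C)=C/CO | intermediate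
6 | (2E,6S,7R)-7-hydroxy-3,7-dimethylnona-2,8-diene-1,6-diyl diacetate | C=C[C@@](C)(O)[C@@H](OC(C)=O)CC/C(C)=C/COC(C)=O | intermediate
7 | propargyl alcohol | C#CCO | starting material
8 | (E)-[3-(dimethylalumanyloxy)-2-methylprop-1-en-1-yl]dimethylalane (not isolated) | C[Al](C)/C=C(\C)CO[Al](C)C | intermediate
9 | (3R,4S,7E,10E)-3,12-dihydroxy-3,7,11-trimethyldodeca-1,7,10-trien-4-yl acetate | C=C[C@@](C)(O)[C@@H](OC(C)=O)CC/C(C)=C/C/C=C(\C)CO | intermediate
10 | 9-BBN adduct of 9 with boron on C2 (not isolated; hydroxyls drawn free) | C1CC2CCCC(C1)B2CC[C@@](C)(O)[C@@H](OC(C)=O)CC/C(C)=C/C/C=C(\C)CO | intermediate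
11 | (2E,5E,9S,10R)-1,10,12-trihydroxy-2,6,10-trimethyldodeca-2,5-dien-9-yl acetate | OCC[C@@](C)(O)[C@@H](OC(C)=O)CC/C(C)=C/C/C=C(\C)CO | intermediate
12 | (2E,5E,9S,10R)-10,12-dihydroxy-2,6,10-trimethyl-1-oxododeca-2,5-dien-9-yl acetate | OCC[C@@](C)(O)[C@@H](OC(C)=O)CC/C(C)=C/C/C=C(\C)C=O | intermediate
13 | (2E,5E,9S,10R)-10-hydroxy-12-iodo-2,6,10-trimethyl-1-oxododeca-2,5-dien-9-yl acetate | ICC[C@@](C)(O)[C@@H](OC(C)=O)CC/C(C)=C/C/C=C(\C)C=O | intermediate
14 | diisopinocampheylborinate of 15 at the C13 oxygen (not isolated) | ICC[C@@](C)(O)[C@@H](OC(C)=O)CC/C(C)=C/C/C=C(\C)[C@@H](OB([C@@H]1C[C@@H]2C[C@@H](C2(C)C)[C@H]1C)[C@@H]1C[C@@H]2C[C@@H](C2(C)C)[C@H]1C)CC=C | intermediate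
15 | (3R,4S,7E,10E,12S)-3,12-dihydroxy-1-iodo-3,7,11-trimethylpentadeca-7,10,14-trien-4-yl acetate | ICC[C@@](C)(O)[C@@H](OC(C)=O)CC/C(C)=C/C/C=C(\C)[C@@H](O)CC=C | intermediate
16 | 2-(bromomethyl)acrylic acid | C=C(CBr)C(=O)O | starting material
17 | 2-[(phenylsulfonyl)methyl]acrylic acid | C=C(CS(=O)(=O)c1ccccc1)C(=O)O | intermediate
18 | (3R,4S,7E,10E,12S)-4-acetoxy-3-hydroxy-1-iodo-3,7,11-trimethylpentadeca-7,10,14-trien-12-yl 2-[(phenylsulfonyl)methyl]prop-2-enoate | ICC[C@@](C)(O)[C@@H](OC(C)=O)CC/C(C)=C/C/C=C(\C)[C@@H](OC(=O)C(=C)CS(=O)(=O)c1ccccc1)CC=C | intermediate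
19 | (6S)-6-[(2E,5E,9S,10R)-9-acetoxy-10-hydroxy-12-iodo-6,10-dimethyldodeca-2,5-dien-2-yl]-3-[(phenylsulfonyl)methyl]-5,6-dihydro-2H-pyran-2-one | ICC[C@@](C)(O)[C@@H](OC(C)=O)CC/C(C)=C/C/C=C(\C)[C@@H]1CC=C(CS(=O)(=O)c2ccccc2)C(=O)O1 | intermediate
20 | (1R,4R,5S,8E,11E,13S) 14-membered carbocycle with the α-methylene δ-lactone bridging C1 and the C13 oxygen, 5-OAc, 4-OH | C=C1[C@@H]2CC[C@@](C)(O)[C@@H](OC(C)=O)CC/C(C)=C/C/C=C(\C)[C@H](C2)OC1=O | intermediate
21 | lithium 2-[(1R,4R,5S,8E,11E,13S)-5-acetoxy-4,13-dihydroxy-4,8,12-trimethylcyclotetradeca-8,11-dien-1-yl]prop-2-enoate (not isolated) | [Li+].[O-]C(=O)C(=C)[C@@H]1CC[C@@](C)(O)[C@@H](OC(C)=O)CC/C(C)=C/C/C=C(\C)[C@@H](O)C1 | intermediate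
22 | CNP0201062.1, methyl 2-[(1R,4R,5S,8E,11E,13S)-5-acetoxy-4,13-dihydroxy-4,8,12-trimethylcyclotetradeca-8,11-dien-1-yl]prop-2-enoate | C=C(C(=O)OC)[C@@H]1CC[C@@](C)(O)[C@@H](OC(C)=O)CC/C(C)=C/C/C=C(\C)[C@@H](O)C1 | target

Total step count: 14. Longest linear sequence: 13 steps (steps 1–9 and 11–14; step 10 is a side branch).

Steps most likely to fail

Step 13 (key step, proposed new method). The slow 14-exo addition to a β-substituted acceptor may lose out to hydrogen-atom transfer within the chain, to stannyl radical attack on the allyl sulfone, or to oligomerisation, and facial selectivity at C1 may erode if the lactone reacts through its other half-chair. The fallback uses known chemistry, sets out from 15 and comes back at 20. Displacement of bromide in 16 with KOAc in DMF gives 2-(acetoxymethyl)acrylic acid F1. DCC/DMAP esterification of 15 with F1 gives the acetoxymethyl acrylate ester F2. Ring-closing metathesis as in step 12 gives the 3-(acetoxymethyl)-5,6-dihydropyran-2-one F3. A tin hydride radical macrocyclisation of established type (Bu3SnH by syringe pump, AIBN, benzene, 80 °C, 2 mM) should add the C2 radical to C1 anti to the C13 side chain and, after hydrogen transfer, give the saturated bridged lactone F4 as a mixture at Cα. DBU in CH2Cl2 then eliminates acetic acid (E1cB) to give 20.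

Step 14. Hydroxide may also cleave the C5 acetate or add to the α-methylene lactone, and the hydroxy carboxylate may relactonise before O-methylation is complete. The fallback sets out from 20 and comes back at 22 in one operation: acid-catalysed transesterification (camphorsulfonic acid, MeOH, rt, quenched with Et3N before concentration), which avoids hydroxide and the carboxylate 21 altogether; it makes no new compound (F0).

Step 3. Payne equilibration at the fully substituted C4 may be slow, so that direct ylide attack at C5 or decomposition competes and the inversion at C4 is incomplete. The fallback sets out from 2 and comes back at 6, keeping the C10 acetate throughout. Sharpless epoxidation of 2 with D-(−)-diethyl tartrate gives the enantiomeric (4R,5R)-epoxy alcohol F5. Ti(OiPr)4-mediated opening with acetic acid at C5 (the carbon remote from the chelating CH2OH, with inversion) gives the C5-acetoxy 3,4-diol F6, now 4R,5S. TEMPO/PhI(OAc)2 oxidises the primary alcohol to the α-hydroxy aldehyde F7, and Wittig methylenation (Ph3P=CH2, THF, −78 to 0 °C) gives 6.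

Further compounds
F1 | step 13 | 2-(acetoxymethyl)acrylic acid | C=C(COC(C)=O)C(=O)O
F2 | step 13 | (3R,4S,7E,10E,12S)-4-acetoxy-3-hydroxy-1-iodo-3,7,11-trimethylpentadeca-7,10,14-trien-12-yl 2-(acetoxymethyl)prop-2-enoate | ICC[C@@](C)(O)[C@@H](OC(C)=O)CC/C(C)=C/C/C=C(\C)[C@@H](OC(=O)C(=C)COC(C)=O)CC=C
F3 | step 13 | (6S)-3-(acetoxymethyl)-6-[(2E,5E,9S,10R)-9-acetoxy-10-hydroxy-12-iodo-6,10-dimethyldodeca-2,5-dien-2-yl]-5,6-dihydro-2H-pyran-2-one | ICC[C@@](C)(O)[C@@H](OC(C)=O)CC/C(C)=C/C/C=C(\C)[C@@H]1CC=C(COC(C)=O)C(=O)O1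
F4 | step 13 | bridged macrocyclic δ-lactone as 20 but with CH(CH2OAc) in place of C(=CH2) at Cα (mixture at Cα) | CC(=O)OCC1[C@@H]2CC[C@@](C)(O)[C@@H](OC(C)=O)CC/C(C)=C/C/C=C(\C)[C@H](C2)OC1=O
F0 | step 14 | none | none
F5 | step 3 | (2E)-5-[(2R,3R)-3-(hydroxymethyl)-3-methyloxiran-2-yl]-3-methylpent-2-en-1-yl acetate | OC[C@@]1(C)O[C@@H]1CC/C(C)=C/COC(C)=O
F6 | step 3 | (2E,6S,7R)-7,8-dihydroxy-3,7-dimethyloct-2-ene-1,6-diyl diacetate | OC[C@@](C)(O)[C@@H](OC(C)=O)CC/C(C)=C/COC(C)=O
F7 | step 3 | (2E,6S,7S)-7-hydroxy-3,7-dimethyl-8-oxooct-2-ene-1,6-diyl diacetate | O=C[C@@](C)(O)[C@@H](OC(C)=O)CC/C(C)=C/COC(C)=O
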